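**Retrosynthetic overview**
1. Target 24 ⇐ α-hydroxy ketone 23 (C1′ by chelation-controlled reduction) ⇐ aryl bromide 20 + (S)-N,N-dimethyllactamide 9 (C2′ from the chiral pool).
2. 20 ⇐ alcohol 18 by acid-triggered C2–O closure (2,3-trans); this is the only ring that is built.
3. 18 ⇐ mesylate 13 + aryl bromide 8 through the key stereospecific 1,2-aryl shift (lactate C–O becomes the C3–aryl bond with inversion), with in-flask aryl capture of the migrated aldehyde.
4. 13 ⇐ dibromide 4 + 9; arenes 4 (ring A) and 8 (ring B) both ⇐ 2,4-dibromo-6-methoxyphenol 3 ⇐ guaiacol 2 ⇐ catechol 1.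
5. Ring order: both benzene rings are carried from 1; the dihydrofuran ring is closed in step 9, after the 1,2-shift has set C3.

Assumption: compound numbers follow first appearance in the forward steps, and (S)-N,N-dimethyllactamide (8 non-hydrogen atoms) is taken as commercially available.

**Route**

Step 1
Reactants: 1 catechol
Product: 2 2-methoxyphenol (guaiacol)
Conditions: MeI (1.0 eq), K2CO3 (1.0 eq), acetone, reflux; distillation
Reagents that add atoms: iodomethane, CI
Why: Williamson O-methylation with limiting base and MeI, where the hydrogen-bonded mono-ether is much less acidic than catechol, so the mono-ether dominates and is distilled from a little veratrole.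

Step 2
Reactants: 2 2-methoxyphenol
Product: 3 2,4-dibromo-6-methoxyphenol
Conditions: Br2 (2.05 eq), AcOH, 10–20 °C
Reagents that add atoms: bromine, BrBr
Why: Electrophilic aromatic bromination in which the free hydroxyl out-directs the methoxy group, so bromine enters para and then ortho to OH.

Step 3
Reactants: 3 2,4-dibromo-6-methoxyphenol
Product: 4 1,5-dibromo-3-methoxy-2-(methoxymethoxy)benzene
Conditions: NaH, MOMCl, THF, 0 °C → rt
Reagents that add atoms: chloromethyl methyl ether, COCCl
Why: Williamson etherification of the sodium phenoxide installs an acid-labile MOM group that later steers the ortho Br/Li exchange and is lost in the ring closure.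

Step 4
Reactants: 3 2,4-dibromo-6-methoxyphenol
Product: 5 1,5-dibromo-2,3-dimethoxybenzene
Conditions: MeI, K2CO3, acetone, reflux
Reagents that add atoms: iodomethane, CI
Why: Williamson O-methylation of the phenol gives the dimethoxy pattern of ring B.

Step 5
Reactants: 5 1,5-dibromo-2,3-dimethoxybenzene
Product: 8 5-bromo-1-(tert-butoxy)-2,3-dimethoxybenzene, via aryllithium 6 (not isolated), via arylmagnesium bromide 7 (not isolated)
Conditions: n-BuLi (1.0 eq), THF, −78 °C; MgBr2·OEt2, −78 → 0 °C; PhCO3t-Bu, 0 °C; aq. NH4Cl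
Reagents that add atoms: tert-butyl peroxybenzoate, CC(C)(C)OOC(=O)c1ccccc1
Why: Chelation-assisted Br/Li exchange takes only the bromide ortho to OMe, and electrophilic oxygenation of the derived aryl Grignard by the perester (tert-butoxy transfer to carbon) gives the protected phenol directly while the para bromide stays.

Step 6
Reactants: 4 1,5-dibromo-3-methoxy-2-(methoxymethoxy)benzene; 9 (S)-N,N-dimethyllactamide
Product: 12 (2S)-1-[5-bromo-3-methoxy-2-(methoxymethoxy)phenyl]-2-hydroxypropan-1-one, via aryllithium 10 (not isolated), via magnesium alkoxide 11 (not isolated)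
Conditions: 4, n-BuLi (1.0 eq), THF, −78 °C; add 11 (from 9, i-PrMgCl, THF, −20 °C), −78 → 0 °C; cold aq. NH4Cl
Reagents that add atoms: none
Why: The bromide next to OMOM exchanges first (chelation), and nucleophilic acyl substitution on a tertiary amide stops at the ketone because the ketone is released only on work-up, so the lactate stereocentre is carried over unchanged.

Step 7
Reactants: 12 (2S)-1-[5-bromo-3-methoxy-2-(methoxymethoxy)phenyl]-2-hydroxypropan-1-one
Product: 13 (2S)-1-[5-bromo-3-methoxy-2-(methoxymethoxy)phenyl]-1-oxopropan-2-yl methanesulfonate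
Conditions: MsCl, Et3N, CH2Cl2, −20 °C
Reagents that add atoms: methanesulfonyl chloride, CS(=O)(=O)Cl
Why: O-sulfonylation of the secondary alcohol at low temperature does not break the C–O bond of the stereocentre, so the S configuration is kept.

Step 8
Reactants: 13 (2S)-1-[5-bromo-3-methoxy-2-(methoxymethoxy)phenyl]-1-oxopropan-2-yl methanesulfonate; 8 5-bromo-1-(tert-butoxy)-2,3-dimethoxybenzene
Product: 18 (2S)-2-[5-bromo-3-methoxy-2-(methoxymethoxy)phenyl]-1-[3-(tert-butoxy)-4,5-dimethoxyphenyl]propan-1-ol (C1 epimers), via aluminium alkoxide 14 (not isolated), via aryllithium 15 (not isolated), via arylalane 16 (not isolated), via aldehyde 17 (not isolated)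
Conditions: 13, DIBAL-H (1.05 eq), CH2Cl2, −78 °C; then 16 (1.5 eq; from 8, n-BuLi, Et2O, −78 → 0 °C, then Et2AlCl, −78 °C), −78 → 0 °C; aq. Rochelle salt
Reagents that add atoms: none
Why: Proposed new method: an arylative pinacol-type rearrangement in which hydride delivery gives aluminium alkoxide 14, the O–Al push and the Lewis-acidic arylalane 16 pulling on the mesylate trigger an anti-periplanar 1,2-shift of the ortho-alkoxyaryl ring with inversion at the lactate carbon (S-mesylate gives S-configured C3, aryl migrating in preference to H), and the mesylato-aluminate so formed, ion-paired with the aluminium-bound aldehyde 17, transfers its aryl group (sp2 carbon in preference to ethyl) before enolisation can erode C3; the closest known reaction type is the organoaluminium-promoted Suzuki–Tsuchihashi semipinacol rearrangement of β-mesyloxy alcohols with in situ hydride or alkyl capture, together with arylalane addition to aldehydes, and the new carbinol centre is formed as an inconsequential epimer mixture.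

Step 9
Reactants: 18 (2S)-2-[5-bromo-3-methoxy-2-(methoxymethoxy)phenyl]-1-[3-(tert-butoxy)-4,5-dimethoxyphenyl]propan-1-ol (C1 epimers)
Product: 20 5-[(2S,3S)-5-bromo-7-methoxy-3-methyl-2,3-dihydro-1-benzofuran-2-yl]-2,3-dimethoxyphenol, via tert-butyl ether 19 (not isolated)
Conditions: TFA/CH2Cl2 (1:4), 0.02 M, 0 °C → rt; aq. NaHCO3
Reagents that add atoms: none
Why: SN1 cyclodehydration in which acid ionises the benzylic alcohol, the ortho ether oxygen closes the five-membered ring with loss of the methoxymethyl group and the tert-butyl ether is cleaved by the same acid, both carbinol epimers converging on the thermodynamically favoured 2,3-trans (2S) isomer because the aryl group ends up anti to the C3 methyl.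

Step 10
Reactants: 20 5-[(2S,3S)-5-bromo-7-methoxy-3-methyl-2,3-dihydro-1-benzofuran-2-yl]-2,3-dimethoxyphenol; 9 (S)-N,N-dimethyllactamide
Product: 23 (2S)-2-hydroxy-1-[(2S,3S)-2-(3-hydroxy-4,5-dimethoxyphenyl)-7-methoxy-3-methyl-2,3-dihydro-1-benzofuran-5-yl]propan-1-one, via dilithio species 21 (not isolated), via lithium alkoxide 22 (not isolated)
Conditions: 20, n-BuLi (2.1 eq), THF, −78 °C; add 22 (2 eq; from 9, n-BuLi 1.0 eq, THF, −78 °C), −78 → 0 °C; cold aq. NH4Cl
Reagents that add atoms: none
Why: The first equivalent of n-BuLi masks the phenol as its lithium phenoxide and the second performs Br/Li exchange; the lactamide is added as its pre-formed lithium alkoxide 22 so that its OH cannot quench 21 and the all-lithium medium keeps the phenoxide-bearing aryl nucleophile from being transmetallated to a less reactive arylmagnesium, and nucleophilic acyl substitution on the tertiary amide stops at the ketone because the tetrahedral adduct is held until work-up, bringing in the three-carbon side chain with its 2′S centre from the chiral pool.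

Step 11
Reactants: 23 (2S)-2-hydroxy-1-[(2S,3S)-2-(3-hydroxy-4,5-dimethoxyphenyl)-7-methoxy-3-methyl-2,3-dihydro-1-benzofuran-5-yl]propan-1-one
Product: 24 (1R,2S)-1-[(2S,3S)-2-(3-hydroxy-4,5-dimethoxyphenyl)-7-methoxy-3-methyl-2,3-dihydro-1-benzofuran-5-yl]propane-1,2-diol
Conditions: Zn(BH4)2 (2 eq), Et2O/THF, −30 → 0 °C; H2O, aq. Rochelle salt
Reagents that add atoms: none
Why: Cram-chelate-controlled reduction in which hydride attacks the zinc-chelated α-hydroxy ketone from the face of the small α-hydrogen, giving the anti (erythro) 1R,2S diol.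

**Compound list**
1 | catechol | Oc1ccccc1O | starting material
2 | 2-methoxyphenol | COc1ccccc1O | intermediate
3 | 2,4-dibromo-6-methoxyphenol | COc1cc(Br)cc(Br)c1O | intermediate
4 | 1,5-dibromo-3-methoxy-2-(methoxymethoxy)benzene | COCOc1c(Br)cc(Br)cc1OC | intermediate
5 | 1,5-dibromo-2,3-dimethoxybenzene | COc1cc(Br)cc(Br)c1OC | intermediate
6 | (5-bromo-2,3-dimethoxyphenyl)lithium | [Li]c1cc(Br)cc(OC)c1OC | intermediate
7 | (5-bromo-2,3-dimethoxyphenyl)magnesium bromide | Br[Mg]c1cc(Br)cc(OC)c1OC | intermediate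
8 | 5-bromo-1-(tert-butoxy)-2,3-dimethoxybenzene | COc1cc(Br)cc(OC(C)(C)C)c1OC | intermediate
9 | (S)-N,N-dimethyllactamide | C[C@H](O)C(=O)N(C)C | starting material
10 | [5-bromo-3-methoxy-2-(methoxymethoxy)phenyl]lithium | [Li]c1cc(Br)cc(OC)c1OCOC | intermediate
11 | chloromagnesium (S)-1-(dimethylamino)-1-oxopropan-2-olate | C[C@H](O[Mg]Cl)C(=O)N(C)C | intermediate
12 | (2S)-1-[5-bromo-3-methoxy-2-(methoxymethoxy)phenyl]-2-hydroxypropan-1-one | C[C@H](O)C(=O)c1cc(Br)cc(OC)c1OCOC | intermediate
13 | (2S)-1-[5-bromo-3-methoxy-2-(methoxymethoxy)phenyl]-1-oxopropan-2-yl methanesulfonate | C[C@H](OS(C)(=O)=O)C(=O)c1cc(Br)cc(OC)c1OCOC | intermediate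
14 | diisobutylaluminium (2S)-1-[5-bromo-3-methoxy-2-(methoxymethoxy)phenyl]-2-(methanesulfonyloxy)propan-1-olate (C1 epimers) | C[C@H](OS(C)(=O)=O)C(O[Al](CC(C)C)CC(C)C)c1cc(Br)cc(OC)c1OCOC | intermediate
15 | [3-(tert-butoxy)-4,5-dimethoxyphenyl]lithium | [Li]c1cc(OC)c(OC)c(OC(C)(C)C)c1 | intermediate
16 | [3-(tert-butoxy)-4,5-dimethoxyphenyl]diethylaluminium | CC[Al](CC)c1cc(OC)c(OC)c(OC(C)(C)C)c1 | intermediate
17 | (2S)-2-[5-bromo-3-methoxy-2-(methoxymethoxy)phenyl]propanal (aluminium-bound) | C[C@H](C=O)c1cc(Br)cc(OC)c1OCOC | intermediate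
18 | (2S)-2-[5-bromo-3-methoxy-2-(methoxymethoxy)phenyl]-1-[3-(tert-butoxy)-4,5-dimethoxyphenyl]propan-1-ol (C1 epimers) | C[C@H](C(O)c1cc(OC)c(OC)c(OC(C)(C)C)c1)c1cc(Br)cc(OC)c1OCOC | intermediate
19 | (2S,3S)-5-bromo-2-[3-(tert-butoxy)-4,5-dimethoxyphenyl]-7-methoxy-3-methyl-2,3-dihydro-1-benzofuran | COc1cc([C@H]2Oc3c(OC)cc(Br)cc3[C@@H]2C)cc(OC(C)(C)C)c1OC | intermediate
20 | 5-[(2S,3S)-5-bromo-7-methoxy-3-methyl-2,3-dihydro-1-benzofuran-2-yl]-2,3-dimethoxyphenol | COc1cc([C@H]2Oc3c(OC)cc(Br)cc3[C@@H]2C)cc(O)c1OC | intermediate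
21 | lithium 5-[(2S,3S)-5-lithio-7-methoxy-3-methyl-2,3-dihydro-1-benzofuran-2-yl]-2,3-dimethoxyphenolate | COc1cc([C@H]2Oc3c(OC)cc([Li])cc3[C@@H]2C)cc(O[Li])c1OC | intermediate
22 | lithium (S)-1-(dimethylamino)-1-oxopropan-2-olate | C[C@H](O[Li])C(=O)N(C)C | intermediate
23 | (2S)-2-hydroxy-1-[(2S,3S)-2-(3-hydroxy-4,5-dimethoxyphenyl)-7-methoxy-3-methyl-2,3-dihydro-1-benzofuran-5-yl]propan-1-one | COc1cc([C@H]2Oc3c(OC)cc(C(=O)[C@H](C)O)cc3[C@@H]2C)cc(O)c1OC | intermediate
24 | (1R,2S)-1-[(2S,3S)-2-(3-hydroxy-4,5-dimethoxyphenyl)-7-methoxy-3-methyl-2,3-dihydro-1-benzofuran-5-yl]propane-1,2-diol (CNP0229216.1) | COc1cc([C@H]2Oc3c(OC)cc([C@@H](O)[C@H](C)O)cc3[C@@H]2C)cc(O)c1OC | target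

**Count**
Total steps: 11. Longest linear sequence: 9 steps (1, 2, 3, 6, 7, 8, 9, 10, 11); steps 4 and 5 form the ring-B branch that joins at step 8.

**Steps most likely to fail, with fallbacks**

Step 8 (the proposed new step). Risks are ethyl instead of aryl transfer, partial racemisation of aldehyde 17 before capture, and participation of the MOM oxygen instead of the aryl ring. The fallback uses only known chemistry, sets out from 13 and comes back at 18. Compound 13 is put through the established reductive pinacol-type rearrangement (DIBAL-H 2.5 eq, then Et3Al, CH2Cl2, −78 → −20 °C), in which the migrated aldehyde is reduced in the flask to (2S)-2-[5-bromo-3-methoxy-2-(methoxymethoxy)phenyl]propan-1-ol F1. Buffered Dess–Martin oxidation at 0 °C then gives aldehyde 17, which is used at once with aryllithium 15 (from 8, n-BuLi, THF, −78 °C) to return to 18.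

Step 9. Risks are E1 loss of the C3 proton from the benzylic cation (a stilbene that would erode C3) and alkylation of the electron-rich rings by the MOM and tert-butyl fragments. The fallback sets out from 18 and comes back at 19, which is then isolated. The MOM ether alone is removed without protic acid (TMSOTf, 2,2′-bipyridyl, CH2Cl2, 0 °C, then water) to give (2S)-2-(5-bromo-2-hydroxy-3-methoxyphenyl)-1-[3-(tert-butoxy)-4,5-dimethoxyphenyl]propan-1-ol F2. This is closed under neutral Mitsunobu conditions (PPh3, DIAD, THF, 0 °C), an SN2-type dehydrative etherification instead of a free carbocation, to give 19. A short TFA treatment as in step 9 converts 19 into 20 and epimerises at C2 any 2,3-cis isomer that came from the minor carbinol epimer.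

Step 10. Risks are incomplete Br/Li exchange on the phenoxide-bearing substrate and sluggish acylation by the lactamide alkoxide. The fallback sets out from 20 and comes back at 24, bypassing 23 and step 11. Compound 20 is silylated (TBSCl, imidazole, DMF) to tert-butyl{5-[(2S,3S)-5-bromo-7-methoxy-3-methyl-2,3-dihydro-1-benzofuran-2-yl]-2,3-dimethoxyphenoxy}dimethylsilane F3. Br/Li exchange (n-BuLi, THF, −78 °C) and Felkin–Anh (non-chelation) addition to (S)-2-[(tert-butyldimethylsilyl)oxy]propanal, C[C@H](O[Si](C)(C)C(C)(C)C)C=O (lactaldehyde carrying a silyl protecting group; otherwise two steps from ethyl (S)-lactate), give the anti adduct (1R,2S)-2-[(tert-butyldimethylsilyl)oxy]-1-[(2S,3S)-2-{3-[(tert-butyldimethylsilyl)oxy]-4,5-dimethoxyphenyl}-7-methoxy-3-methyl-2,3-dihydro-1-benzofuran-5-yl]propan-1-ol F4. The minor syn epimer is removed by chromatography, and TBAF in THF at 0 °C removes both silyl groups to give 24.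

**Further compounds**
F1 | step 8 | (2S)-2-[5-bromo-3-methoxy-2-(methoxymethoxy)phenyl]propan-1-ol | C[C@H](CO)c1cc(Br)cc(OC)c1OCOC
F2 | step 9 | (2S)-2-(5-bromo-2-hydroxy-3-methoxyphenyl)-1-[3-(tert-butoxy)-4,5-dimethoxyphenyl]propan-1-ol (C1 epimers) | C[C@H](C(O)c1cc(OC)c(OC)c(OC(C)(C)C)c1)c1cc(Br)cc(OC)c1O
F3 | step 10 | tert-butyl{5-[(2S,3S)-5-bromo-7-methoxy-3-methyl-2,3-dihydro-1-benzofuran-2-yl]-2,3-dimethoxyphenoxy}dimethylsilane | COc1cc([C@H]2Oc3c(OC)cc(Br)cc3[C@@H]2C)cc(O[Si](C)(C)C(C)(C)C)c1OC
F4 | step 10 | (1R,2S)-2-[(tert-butyldimethylsilyl)oxy]-1-[(2S,3S)-2-{3-[(tert-butyldimethylsilyl)oxy]-4,5-dimethoxyphenyl}-7-methoxy-3-methyl-2,3-dihydro-1-benzofuran-5-yl]propan-1-ol | COc1cc([C@H]2Oc3c(OC)cc([C@@H](O)[C@H](C)O[Si](C)(C)C(C)(C)C)cc3[C@@H]2C)cc(O[Si](C)(C)C(C)(C)C)c1OC
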